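## Retrosynthetic overview

- Chain numbering: C1 = benzylic CH2, C5 = C=O, C18 = CH3. Target 6 comes from benzyl ether 5 by O-debenzylation.
- 5 is cut at C2–C3, the central bond of the (CH2)4 tether. In conventional synthons both carbons are acceptors (enone β-carbon, alkyl halide carbon). They are joined by reversing the polarity of C3 (homoenolate) and making C2 a primary radical, which meet at nickel.
- Enabling feature: the unbranched C3H2–C4H2–C5(=O) unit is the opened form of the three ring carbons of 1-tridecylcyclopropanol 2 (C5 = carbinol carbon, C3 and C4 = the two equivalent ring CH2). The aryl–C1H2–C2H2 unit is a 3-arylpropanoic acid minus CO2, used as redox-active ester 4.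
- 2 comes from methyl myristate 1 (Kulinkovich). 4 comes from acid 3 and N-hydroxyphthalimide.
- Rings: the benzene ring is bought. The only ring made is the temporary cyclopropane (step 1), and it is opened again in step 3.

Key step: step 3

Remark: the target has no stereocentre and no C=C bond, so no stereocontrol is needed; 3-[4-(benzyloxy)phenyl]propanoic acid is taken as a catalogue compound.

## Route

Step 1
Reactants: 1 methyl tetradecanoate (methyl myristate)
Product: 2 1-tridecylcyclopropan-1-ol
Conditions: EtMgBr (2.5 equiv, slow addition), Ti(OiPr)4 (0.2 equiv), THF, 0 °C to rt; cold aqueous NH4Cl work-up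
Reagents that add atoms: ethylmagnesium bromide, CC[Mg]Br
Why: Kulinkovich cyclopropanol synthesis, in which Ti(OiPr)4 and two EtMgBr lose ethane to give a titanacyclopropane that acts as a 1,2-dicarbanion and adds twice to the carbonyl of an unhindered fatty methyl ester (the standard substrate class), with no stereocentre arising because the two new ring CH2 groups are equivalent.

Step 2
Reactants: 3 3-[4-(benzyloxy)phenyl]propanoic acid
Product: 4 1,3-dioxoisoindolin-2-yl 3-[4-(benzyloxy)phenyl]propanoate (N-hydroxyphthalimide redox-active ester)
Conditions: N-hydroxyphthalimide (1.05 equiv), DIC (1.1 equiv), DMAP (0.1 equiv), CH2Cl2, rt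
Reagents that add atoms: N-hydroxyphthalimide, O=C1c2ccccc2C(=O)N1O
Why: Steglich-type carbodiimide esterification, in which DIC activates the acid as its O-acylisourea and DMAP relays the acyl group to the acidic N–OH of N-hydroxyphthalimide while the benzyl ether stays untouched.

Step 3
Reactants: 2 1-tridecylcyclopropan-1-ol (1.5 equiv), 4 1,3-dioxoisoindolin-2-yl 3-[4-(benzyloxy)phenyl]propanoate
Product: 5 1-[4-(benzyloxy)phenyl]octadecan-5-one
Conditions: NiCl2·glyme (10 mol %), 2,2'-bipyridine (15 mol %), Et3N (2.5 equiv), DMA–THF, 40 °C, N2
Reagents that add atoms: none
Why: Under Et3N the hydroxyl of 2 binds to Ni(II) and the strained ring opens by two-electron β-carbon elimination to a β-nickelated ketone (homoenolate), which unveils the C5 carbonyl and turns C3 into a donor carbon, while low-valent nickel passes one electron to the phthalimide unit of 4, which fragments into phthalimide anion, CO2 and the primary 2-arylethyl radical centred on C2; capture of this radical at nickel and C(sp3)–C(sp3) reductive elimination from Ni(III) form the C2–C3 bond and return Ni(I). The closest known reaction type is the nickel-catalysed β-alkylation of cyclopropanol-derived homoenolates with N-hydroxyphthalimide esters, which covers 1-alkylcyclopropanols and primary alkyl esters, so this is an application to a new pair of partners. No ring is closed (the temporary three-membered ring is opened) and no stereocentre is created. The step needs regioselective ring opening and cross- over homo-coupling: the first is secured because the two ring CH2 groups of 2 are equivalent and either C–C cleavage gives the same homoenolate, the second because the partners are activated by orthogonal events (two-electron opening at Ni(II) versus one-electron reduction) in an overall redox-neutral process without external reductant. β-Hydride elimination at the homoenolate stage is not a dead end, because the resulting enone accepts the same radical at its terminal carbon and so forms the same bond. The aryl benzyl ether, the new dialkyl ketone and the saturated chain are inert to nickel/bipyridine at 40 °C.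

Step 4
Reactants: 5 1-[4-(benzyloxy)phenyl]octadecan-5-one
Product: 6 1-(4-hydroxyphenyl)octadecan-5-one (target)
Conditions: H2 (1 atm), 10% Pd/C, EtOAc–EtOH, rt
Reagents that add atoms: none
Why: Catalytic hydrogenolysis of an aryl benzyl ether over Pd/C at 1 atm and room temperature cleaves only the benzylic C–O bond, since an isolated dialkyl ketone, the phenol ring and the alkyl chain are not reduced under these conditions.

## Compound list

1 | methyl tetradecanoate | CCCCCCCCCCCCCC(=O)OC | starting material
2 | 1-tridecylcyclopropan-1-ol | CCCCCCCCCCCCCC1(O)CC1 | intermediate
3 | 3-[4-(benzyloxy)phenyl]propanoic acid | OC(=O)CCc1ccc(OCc2ccccc2)cc1 | starting material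
4 | 1,3-dioxoisoindolin-2-yl 3-[4-(benzyloxy)phenyl]propanoate | O=C(CCc1ccc(OCc2ccccc2)cc1)ON1C(=O)c2ccccc2C1=O | intermediate
5 | 1-[4-(benzyloxy)phenyl]octadecan-5-one | CCCCCCCCCCCCCC(=O)CCCCc1ccc(OCc2ccccc2)cc1 | intermediate
6 | 1-(4-hydroxyphenyl)octadecan-5-one | CCCCCCCCCCCCCC(=O)CCCCc1ccc(O)cc1 | target

Total step count: 4. Longest linear sequence: 3 steps (1 → 2 → 5 → 6, or 3 → 4 → 5 → 6).

## Steps most likely to fail

**Step 3.**
- Risk: the homoenolate may be lost by protonation or β-hydride elimination before it meets the radical. The activated ester may transfer its acyl group to the tertiary alkoxide. The unstabilised primary radical may self-couple or abstract hydrogen.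
- Fallback: it separates ring opening from bond formation, sets out from 2 and 4 and comes back at 5. Electrophilic ring opening of 2 with NBS (CH2Cl2, 0 °C) should give 1-bromohexadecan-3-one F1. Elimination with Et3N (Et2O, rt) should give hexadec-1-en-3-one F2. A photoredox decarboxylative Giese addition of 4 to this enone (Ru(bpy)3(PF6)2, Hantzsch ester, iPr2NEt, CH2Cl2, blue LEDs, rt) then makes the same C2–C3 bond and delivers 5.

**Step 1.**
- Risk: plain 1,2-addition of the Grignard reagent to the ester may compete. Titanium turnover may stall. The cyclopropanol may isomerise by ring opening during work-up or on silica.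
- Fallback: it avoids the three-membered ring altogether, sets out from 1 and comes back at 5. Aminolysis of 1 with MeNH(OMe)·HCl and iPrMgCl (THF, −20 °C) should give N-methoxy-N-methyltetradecanamide F3. Vinylmagnesium bromide (THF, 0 °C, inverse quench into cold dilute acid) should convert it into hexadec-1-en-3-one F2. This enone is joined to 4 by the Giese addition described above to give 5.

**Step 4.**
- Risk: the palladium surface may be poisoned by traces of bipyridine, phthalimide or nickel carried over. The waxy substrate may react slowly for lack of solubility. Forcing the reaction may start reduction of the ketone.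
- Fallback: it replaces reduction by Lewis-acid cleavage, sets out from 5 and comes back at 6. BCl3 with pentamethylbenzene as cation scavenger (CH2Cl2, −78 °C) removes the benzyl group as a benzyl cation that is trapped by the scavenger, and the ketone is left alone. It makes no compound outside the list (entry F0).

## Further compounds

F1 | step 3 | 1-bromohexadecan-3-one | CCCCCCCCCCCCCC(=O)CCBr
F2 | step 3 | hexadec-1-en-3-one | CCCCCCCCCCCCCC(=O)C=C
F3 | step 1 | N-methoxy-N-methyltetradecanamide | CCCCCCCCCCCCCC(=O)N(C)OC
F0 | step 4 | none | none
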